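Target in blue cannot pass 36.7% of the starting material charged, since each target takes one reagent and the 1.10 M of reagent charged is less than the 3.0 M of starting material. How far below that line a flask stops depends on what else takes the reagent.

| flask | starting material | reagent | temperature | remark | time |
|---|---|---|---|---|---|
| summer | 1.4 M | 1.1 M | 75 °C | run made earlier |  |
| noon | 1.4 M | 1.1 M | 95 °C | run made earlier |  |
| blue | 3.0 M | 1.10 M | 80 °C |  | 20 min |
| ochre | 1.0 M | 1.10 M | 110 °C |  | 20 min |

| run | time / min | target / % | starting material / % |
|---|---|---|---|
| summer | 15.0 | 25.8 | 72.4 |
| summer | 30.0 | 35.8 | 62.4 |
| summer | 50.0 | 42.1 | 54.9 |
| summer | 60.0 | 44.7 | 52.4 |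
| noon | 5.00 | 28.7 | 69.9 |
| noon | 10.0 | 37.7 | 59.8 |
| noon | 15.0 | 42.9 | 54.4 |
| noon | 20.0 | 45.9 | 51.1 |

(each reading ± 0.3 percentage points)

- percentages count the starting material that a species holds: one side product counts as two
- target is meant together with its idle adduct
- candidate steps: starting material + reagent -> target; 2 starting material -> side product; 2 reagent -> self-condensation product; reagent + target <-> idle adduct

- which one finishes higher in amount of target, in percent of the starting material charged ("neither" within 2 percentage points) (blue / ochre / neither)
- amount of target at the end, in percent of the starting material charged, blue
- amount of target at the end, in percent of the starting material charged, ochre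

The noon run gives a ledger for its reagent charge of 1.1 M, taken between 15.0 min and 20.0 min. The first entry is target, 0.622 M on average. The second is free reagent, which has to be read from the rate. Over noon's first 5.00 min, the rate constant k, taken as first order in each partner, reads 0.0752 /M/min. The late rate of 0.00840 M/min then implies 0.151 M free, a reading that carries the scatter of a small difference. The books close with 0.327 M of reagent held or lost elsewhere, which these readings cannot assign to self-condensation product or idle adduct.

The reagent price π, the reagent gone per target counted, is therefore 1.53. At this price, a reagent charge pays for all the starting material only where the charge ratio of reagent to starting material exceeds π. Ochre's ratio of 1.10 lies below π, so at this price its reagent pays for less target than its starting material allows, despite reagent's excess on paper. But π counts held reagent as gone, and the adduct step can run back, so this is an estimate for a run of this length, not a ceiling on ochre. If a whole charge went at this price, blue would hold 24.0% and ochre 72.1%. This reckoning expects each flask a little lower, by its remaining free reagent.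

The forecast says ochre, with 26% (21% to 30%) for blue and 52% (44% to 61%) for ochre, where “about half is wasted”, so the ochre figure here stands above its range.

The flasks give ochre as the higher: blue 22.3%, ochre 66.3%.

    starting material + reagent → target (k = 0.260 /M/min, Ea = 69.0 kJ/mol)
    2 starting material → side product (k = 0.00404 /M/min, Ea = 73.0 kJ/mol)
    2 reagent → self-condensation product (k = 0.0136 /M/min, Ea = 83.0 kJ/mol)
    reagent + target ⇌ idle adduct, settled at all times (K = 11.7 /M, ΔH = 9.00 kJ/mol)
    (constants at 110 °C)

With free reagent at 9.2% of its charge in blue and 7.0% in ochre, π gives 21.8% for blue and 67.1% for ochre. Ochre's idle adduct holds 31.3% of the starting material charged at 20.0 min, each unit tying up one reagent beyond the one its target cost. The wearing away of reagent is the main reason why ochre stops at 66.3%: the same run without it ends at 98.3%.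

The runs are simulated from invented constants, and the scatter is random.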